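**Strategy.** The ten-membered carbocycle is unveiled, not closed. The ketone carbon C1 and the lactone carbinol carbon C6 are the two carbons of a tetrasubstituted alkene shared by a 7-oxanorbornene (oxolane bridgeheads C7 and C10) and a cyclohexadiene (C1–C6). Ozonolysis of that ring-fusion alkene merges the two six-membered carbocycles into the oxa-bridged cyclodecene-dione, with C7, C8 and C10 already set and the C4=C5 alkene held Z. The precursor is the enantiopure exo-8-methacryloyloxy, 7-ethynyl, 10-methyl 7-oxanorbornene fused to the 4-methylcyclohexadiene, made by furan Diels–Alder chemistry. Reduction, directed epoxidation and carbonylative lactonisation then finish the target.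

Key step: step 9

Remark: atom labels C1–C10 run around the ten-membered carbocycle (C1 ketone, C4/C5 oxirane, C6 lactone carbinol, C7/C10 oxolane bridgeheads, C8 ester carbon, C11 the ethynyl carbon on C7); the C8 oxygen is carried through the key step as the methacrylate and the alkyne as the free ethynyl group (spectator groups only); racemic intermediates are drawn as the enantiomer that is carried on; the empirical size rule for lipases is assumed to hold in step 7.

**Step 1**
Reactants: 1 3-methylcyclohex-2-en-1-one; 2 1-acetyl-1H-benzotriazole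
Product: 3 6-acetyl-3-methylcyclohex-2-en-1-one (racemic, mainly enolised)
Conditions: LiN(iPr)2 (2.1 equiv), THF, −78 °C; then 2, −78 → 0 °C; aq NH4Cl
Reagents that add atoms: none
Why: Kinetic deprotonation at the α′-carbon and C-acylation of the lithium enolate by the N-acylbenzotriazole (Claisen-type enolate acylation) should give the β-diketone, the second equivalent of base absorbing its acidic proton; no lasting stereocenter is formed.

**Step 2**
Reactants: 3 6-acetyl-3-methylcyclohex-2-en-1-one
Product: 4 2-acetyl-5-methylcyclohexa-1,5-dien-1-yl trifluoromethanesulfonate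
Conditions: NaH, CH2Cl2, 0 °C; Tf2O, −78 → 0 °C
Reagents that add atoms: trifluoromethanesulfonic anhydride, O=S(=O)(OS(=O)(=O)C(F)(F)F)C(F)(F)F
Why: O-sulfonylation of the sodium enolate of a 2-acylcyclohexanone (enol triflate formation) is expected at the ring oxygen, because the endocyclic enol dominates and its triflate is the linearly conjugated dienyl ester.

**Step 3**
Reactants: 4 2-acetyl-5-methylcyclohexa-1,5-dien-1-yl trifluoromethanesulfonate; 5 3-(trimethylsilyl)prop-2-ynal
Product: 7 3,6-dimethyl-1-[(trimethylsilyl)ethynyl]-4,5-dihydro-2-benzofuran, via hydroxy enone 6 (not isolated)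
Conditions: CrCl2 (4 equiv), NiCl2 (2 mol %), DMF, 23 °C; then PPTS (cat.), CH2Cl2, 23 °C
Reagents that add atoms: none
Why: Nozaki–Hiyama–Kishi coupling (oxidative addition of the dienyl triflate to zerovalent nickel, transmetalation to chromium, aldehyde-selective addition) should give the Z-γ-hydroxy enone, whose hydroxyl adds to the neighbouring acetyl group and loses water (Paal–Knorr-type cyclodehydration) to the furan; the carbinol stereocenter disappears.

**Step 4**
Reactants: 7 3,6-dimethyl-1-[(trimethylsilyl)ethynyl]-4,5-dihydro-2-benzofuran; 8 (Z)-1,2-bis(phenylsulfonyl)ethene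
Product: 9 4,7-dimethyl-2,3-bis(phenylsulfonyl)-1-[(trimethylsilyl)ethynyl]-1,2,3,4,5,6-hexahydro-1,4-epoxynaphthalene (racemic cis-disulfone, endo and exo adducts used together)
Conditions: toluene, 60 °C, dark
Reagents that add atoms: none
Why: Diels–Alder reaction of the electron-rich tetrasubstituted furan with a doubly activated, symmetrical dienophile serving as an acetylene equivalent avoids any orientation problem (the methyl, alkynyl and vinyl substituents of the furan direct an unsymmetrical dienophile in opposing senses); the bridgeheads C7 and C10 form as a racemate and the sulfonyl configuration is irrelevant.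

**Step 5**
Reactants: 9 the disulfone cycloadduct
Product: 10 4,7-dimethyl-1-[(trimethylsilyl)ethynyl]-1,4,5,6-tetrahydro-1,4-epoxynaphthalene (racemic)
Conditions: Na/Hg amalgam (5% Na), NaH2PO4, THF–MeOH, −20 °C
Reagents that add atoms: none
Why: Reductive elimination of the vicinal disulfone by sodium amalgam should unveil the strained C8=C9 alkene of the 7-oxanorbornadiene without touching the silyl alkyne, the diene or the bridgeheads.

**Step 6**
Reactants: 10 the oxanorbornadiene
Product: 13 racemic exo-alcohol rac-(1R*,2S*,4R*)-1-ethynyl-4,7-dimethyl-1,2,3,4,5,6-hexahydro-1,4-epoxynaphthalen-2-ol, via organoborane 11 (not isolated), via silyl alkynol 12 (not isolated)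
Conditions: 9-BBN (1.1 equiv), THF, 0 → 23 °C; NaOH, H2O2, 0 °C; then K2CO3, MeOH, 23 °C
Reagents that add atoms: hydrogen peroxide, OO
Why: Hydroboration–oxidation of the strained disubstituted alkene should occur syn from the exo face (oxygen-bridge side), and boron should go to C8 because the linear, inductively withdrawing alkynyl bridgehead C7 is both smaller and more electron-poor than the methyl bridgehead C10; oxidation with retention sets the exo C8 carbinol relative to C7/C10, and carbonate methanolysis removes the C-silyl group.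

**Step 7**
Reactants: 13 the racemic exo-alcohol
Product: 14 (1R,2S,4R)-1-ethynyl-4,7-dimethyl-1,2,3,4,5,6-hexahydro-1,4-epoxynaphthalen-2-ol
Conditions: immobilised Burkholderia cepacia lipase, vinyl acetate, t-BuOMe, 30 °C, run to just past half conversion; chromatography
Reagents that add atoms: none
Why: Lipase-catalysed kinetic resolution by enantioselective transesterification: with the quaternary C7 as the large and the C9 methylene as the medium substituent, the (2R)-alcohol should be acetylated and the required (2S)-alcohol recovered, which fixes the absolute configuration of C7, C8 and C10.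

**Step 8**
Reactants: 14 the (1R,2S,4R)-alcohol; 15 methacrylic anhydride
Product: 16 (1R,2S,4R)-1-ethynyl-4,7-dimethyl-1,2,3,4,5,6-hexahydro-1,4-epoxynaphthalen-2-yl 2-methylprop-2-enoate (exo ester)
Conditions: DMAP (0.2 equiv), Et3N, CH2Cl2, 0 → 23 °C
Reagents that add atoms: none
Why: DMAP-catalysed acylation of the hindered secondary alcohol installs the target's ester before the key step, so that no hydroxyl has to be freed next to the lactone later; no stereocenter is touched.

**Step 9**
Reactants: 16 the oxanorbornene-fused cyclohexadiene methacrylate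
Product: 19 (1S,3Z,8R,10S)-1-ethynyl-4,8-dimethyl-2,7-dioxo-11-oxabicyclo[6.2.1]undec-3-en-10-yl 2-methylprop-2-enoate, via primary ozonide 17 (not isolated), via secondary ozonide 18 (not isolated)
Conditions: O3 (1.0 equiv, added as a titrated saturated solution in CH2Cl2), CH2Cl2, −78 °C; then PPh3, −78 → 23 °C
Reagents that add atoms: ozone, [O-][O+]=O
Why: Ozone adds in a concerted (3+2) cycloaddition to the strained, pyramidalised tetrasubstituted C1=C6 alkene; the primary ozonide cycloreverts to a ketone and a carbonyl oxide that stay tethered and recombine to the secondary ozonide, which PPh3 reduces to the 1,6-diketone. The closest known reaction is the ozonolysis of the ring-fusion alkene of Δ9,10-octalin-type bicycles to cyclodecane-1,6-diones. No ring is closed: cutting the bond common to the carbocycle of the 7-oxanorbornene (C6–C7–C8–C9–C10–C1) and the cyclohexadiene (C1–C6) leaves the ten-membered ring C1–C10, still spanned by the oxolane oxygen. No stereocenter is formed; C7, C8 and C10 come from 16 and the C4=C5 alkene stays Z because it was cis in a six-membered ring. The step needs chemoselectivity for C1=C6 over the trisubstituted C4=C5 alkene, the methacrylate and the ethynyl group: strain relief and higher substitution favour C1=C6, the enoate and the alkyne react with ozone far more slowly, the surviving alkene becomes a deactivated enone once C6 is a ketone, and only one equivalent of ozone is delivered.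

**Step 10**
Reactants: 19 the oxa-bridged cyclodecenedione
Product: 20 (1R,2R,3Z,8R,10S)-1-ethynyl-2-hydroxy-4,8-dimethyl-7-oxo-11-oxabicyclo[6.2.1]undec-3-en-10-yl 2-methylprop-2-enoate (the 6R allylic alcohol)
Conditions: NaBH4 (1.0 equiv), CeCl3·7H2O (1.2 equiv), MeOH–CH2Cl2, −78 °C
Reagents that add atoms: none
Why: Luche reduction should attack the conjugated C6 carbonyl 1,2 and in preference to the hindered saturated C1 ketone; cerium bridging the C6 carbonyl oxygen and the oxolane oxygen on C7 (chelation control) turns the outer face of the medium ring, the side of the ethynyl group, toward the hydride and should give the (6R)-alcohol.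

**Step 11**
Reactants: 20 the allylic alcohol
Product: 21 the (4R,5S)-4,5-epoxide of 20, oxirane oxygen cis to the C6 hydroxyl
Conditions: VO(acac)2 (5 mol %), t-BuOOH (1.5 equiv), CH2Cl2, 0 → 23 °C
Reagents that add atoms: tert-butyl hydroperoxide, CC(C)(C)OO
Why: Vanadium-catalysed hydroxyl-directed epoxidation: the vanadate ester of the C6 hydroxyl delivers the peroxide oxygen to the alkene face syn to it, which for Z-cycloalkenols of medium rings gives the cis-epoxy alcohol (attack anti to the C6–C7 ring bond), setting C4 and C5; the methacrylate, the ethynyl group and the ketone are not substrates.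

**Step 12**
Reactants: 21 the epoxy alcohol
Product: 22 CNP0241021.1 (target)
Conditions: PdI2 (5 mol %), PBu3 (10 mol %), CO (7 atm), MeCN, 60 °C
Reagents that add atoms: carbon monoxide, [C-]#[O+]
Why: Palladium-catalysed cyclocarbonylation of a 3-butyn-1-ol: the C6 alkoxide and CO form an alkoxycarbonyl complex of divalent palladium that adds syn across the ethynyl group with the acyl carbon on C11, and protonolysis of the vinyl–palladium bond releases the α-methylene-γ-lactone; O8 is already acylated so only O6 can cyclise, and C6 and C7 keep their configuration.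

**Compound list**
1 | 3-methylcyclohex-2-en-1-one | CC1=CC(=O)CCC1 | starting material
2 | 1-acetyl-1H-benzotriazole | CC(=O)n1nnc2ccccc12 | starting material
3 | 6-acetyl-3-methylcyclohex-2-en-1-one (racemic, enolised) | CC(=O)C1CCC(C)=CC1=O | intermediate
4 | 2-acetyl-5-methylcyclohexa-1,5-dien-1-yl trifluoromethanesulfonate | CC(=O)C1=C(OS(=O)(=O)C(F)(F)F)C=C(C)CC1 | intermediate
5 | 3-(trimethylsilyl)prop-2-ynal | C[Si](C)(C)C#CC=O | starting material
6 | 1-{2-[1-hydroxy-3-(trimethylsilyl)prop-2-yn-1-yl]-4-methylcyclohexa-1,3-dien-1-yl}ethan-1-one (racemic, not isolated) | CC(=O)C1=C(C(O)C#C[Si](C)(C)C)C=C(C)CC1 | intermediate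
7 | 3,6-dimethyl-1-[(trimethylsilyl)ethynyl]-4,5-dihydro-2-benzofuran | Cc1oc(C#C[Si](C)(C)C)c2c1CCC(C)=C2 | intermediate
8 | (Z)-1,2-bis(phenylsulfonyl)ethene | O=S(=O)(/C=C\S(=O)(=O)c1ccccc1)c1ccccc1 | starting material
9 | 4,7-dimethyl-2,3-bis(phenylsulfonyl)-1-[(trimethylsilyl)ethynyl]-1,2,3,4,5,6-hexahydro-1,4-epoxynaphthalene (racemic, cis-disulfone, sulfonyl carbons unassigned) | O=S(=O)(c4ccccc4)C1C(S(=O)(=O)c5ccccc5)[C@@]2(C)O[C@]1(C#C[Si](C)(C)C)C3=C2CCC(C)=C3 | intermediate
10 | 4,7-dimethyl-1-[(trimethylsilyl)ethynyl]-1,4,5,6-tetrahydro-1,4-epoxynaphthalene (racemic) | C1=C[C@@]2(C)O[C@]1(C#C[Si](C)(C)C)C3=C2CCC(C)=C3 | intermediate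
11 | 9-{exo-4,7-dimethyl-1-[(trimethylsilyl)ethynyl]-1,2,3,4,5,6-hexahydro-1,4-epoxynaphthalen-2-yl}-9-borabicyclo[3.3.1]nonane (racemic, not isolated) | B1(C2CCCC1CCC2)[C@H]3C[C@@]4(C)O[C@]3(C#C[Si](C)(C)C)C5=C4CCC(C)=C5 | intermediate
12 | exo-4,7-dimethyl-1-[(trimethylsilyl)ethynyl]-1,2,3,4,5,6-hexahydro-1,4-epoxynaphthalen-2-ol (racemic, not isolated) | O[C@H]1C[C@@]2(C)O[C@]1(C#C[Si](C)(C)C)C3=C2CCC(C)=C3 | intermediate
13 | rac-(1R*,2S*,4R*)-1-ethynyl-4,7-dimethyl-1,2,3,4,5,6-hexahydro-1,4-epoxynaphthalen-2-ol (exo-alcohol, racemate) | O[C@H]1C[C@@]2(C)O[C@]1(C#C)C3=C2CCC(C)=C3 | intermediate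
14 | (1R,2S,4R)-1-ethynyl-4,7-dimethyl-1,2,3,4,5,6-hexahydro-1,4-epoxynaphthalen-2-ol (single enantiomer) | O[C@H]1C[C@@]2(C)O[C@]1(C#C)C3=C2CCC(C)=C3 | intermediate
15 | methacrylic anhydride | C=C(C)C(=O)OC(=O)C(C)=C | starting material
16 | (1R,2S,4R)-1-ethynyl-4,7-dimethyl-1,2,3,4,5,6-hexahydro-1,4-epoxynaphthalen-2-yl 2-methylprop-2-enoate | C=C(C)C(=O)O[C@H]1C[C@@]2(C)O[C@]1(C#C)C3=C2CCC(C)=C3 | intermediate
17 | primary ozonide of 16 (1,2,3-trioxolane across C1/C6, not isolated) | C=C(C)C(=O)O[C@H]1C[C@@]2(C)O[C@]1(C#C)C34OOOC24CCC(C)=C3 | intermediate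
18 | secondary ozonide of 16 (1,2,4-trioxolane bridging C1 and C6, not isolated) | C=C(C)C(=O)O[C@H]1C[C@@]2(C)O[C@]1(C#C)C3(OO5)OC25CCC(C)=C3 | intermediate
19 | (1S,3Z,8R,10S)-1-ethynyl-4,8-dimethyl-2,7-dioxo-11-oxabicyclo[6.2.1]undec-3-en-10-yl 2-methylprop-2-enoate | C=C(C)C(=O)O[C@H]1C[C@@]2(C)O[C@]1(C#C)C(=O)/C=C(/C)CCC2=O | intermediate
20 | (1R,2R,3Z,8R,10S)-1-ethynyl-2-hydroxy-4,8-dimethyl-7-oxo-11-oxabicyclo[6.2.1]undec-3-en-10-yl 2-methylprop-2-enoate | C=C(C)C(=O)O[C@H]1C[C@@]2(C)O[C@]1(C#C)[C@H](O)/C=C(/C)CCC2=O | intermediate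
21 | (4R,5S)-4,5-epoxide of 20, oxirane oxygen cis to the (6R)-hydroxyl | C=C(C)C(=O)O[C@H]1C[C@@]2(C)O[C@]1(C#C)[C@H](O)[C@@H]1O[C@]1(C)CCC2=O | intermediate
22 | CNP0241021.1 | C=C(C)C(=O)O[C@H]1C[C@@]2(C)O[C@@]13C(=C)C(=O)O[C@@H]3[C@@H]1O[C@]1(C)CCC2=O | target

**Total step count:** 12. **Longest linear sequence:** 12 steps (from 1).

**Steps most likely to fail**

1. Step 9. Ozone may also attack the trisubstituted C4=C5 alkene of the diene, so that cleavage is not confined to the ring fusion. Fallback: use the exo C8 hydroxyl to direct the oxidant, setting out from 14. Hydroxyl-directed epoxidation (VO(acac)2, t-BuOOH, CH2Cl2) of the homoallylic alcohol should oxidise only C1=C6, from the exo face, to the epoxy alcohol F1. Periodic acid (H5IO6, THF–H2O, 0 °C) opens the epoxide to the triol F2 and cleaves its glycol in the same flask to the hydroxy dione F3. Acylation with 15 (DMAP, Et3N) returns to the route at 19.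

2. Step 6. Boron may be delivered to C9 as well as C8, or the silyl alkyne may be hydroborated. Fallback: deliver the C8 oxygen intramolecularly from a hydroxymethyl group on C7 and build the alkyne afterwards, setting out from 4.
   - Nozaki–Hiyama–Kishi coupling with (tert-butyldimethylsilyloxy)acetaldehyde and cyclodehydration as in step 3 give, through the hydroxy enone F4, the silyloxymethyl furan F5.
   - Cycloaddition with 8 and amalgam elimination as in steps 4 and 5 give the disulfone F6 and the oxanorbornadiene F7; Bu4NF frees the bridgehead carbinol F8.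
   - (HMe2Si)2NH gives the hydridosilyl ether F9, which closes under Pt2[(CH2=CHSiMe2)2O]3 catalysis by 5-exo hydrosilylation on the exo face of C8 to the oxasilolane F10 (the tether cannot reach C9 and the tetrasubstituted alkene is inert). Tamao oxidation (H2O2, KF, KHCO3) with retention gives the exo-diol F11.
   - Both hydroxyls are silylated (Et3SiCl, imidazole) to the bis(triethylsilyl) ether F12; Swern oxidation converts only the primary silyl ether into the aldehyde F13; the Ohira–Bestmann reagent (K2CO3, MeOH) gives the silyl-protected alkynol F14; PPTS in MeOH removes the silyl ether and returns to the route at 13.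

3. Step 10. Hydride may enter from both faces of the C6 carbonyl if chelation is weak, or the C1 ketone may be reduced as well. Fallback: replace substrate control by catalyst control, from 19 directly to 20. Corey–Bakshi–Shibata reduction with (S)-2-methyl-CBS-oxazaborolidine and catecholborane in toluene at −78 °C (the catalyst enantiomer matched to the 6R alcohol if the quaternary C7 acts as the large group) reduces enones in preference to hindered saturated ketones and makes no new compound.

**Further compounds**
F1 | step 9 | exo-4a,8a-epoxide of 14 (epoxy alcohol) | O[C@H]1C[C@@]2(C)O[C@]1(C#C)C34OC24CCC(C)=C3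
F2 | step 9 | 2,4a,8a-triol from hydrolysis of F1 (not isolated) | O[C@H]1C[C@@]2(C)O[C@]1(C#C)C3(O)C2(O)CCC(C)=C3
F3 | step 9 | (3Z)-1-ethynyl-10-hydroxy-4,8-dimethyl-11-oxabicyclo[6.2.1]undec-3-ene-2,7-dione | O[C@H]1C[C@@]2(C)O[C@]1(C#C)C(=O)/C=C(/C)CCC2=O
F4 | step 6 | 1-{2-[2-(tert-butyldimethylsilyloxy)-1-hydroxyethyl]-4-methylcyclohexa-1,3-dien-1-yl}ethan-1-one (not isolated) | CC(=O)C1=C(C(O)CO[Si](C)(C)C(C)(C)C)C=C(C)CC1
F5 | step 6 | 1-[(tert-butyldimethylsilyloxy)methyl]-3,6-dimethyl-4,5-dihydro-2-benzofuran | Cc1oc(CO[Si](C)(C)C(C)(C)C)c2c1CCC(C)=C2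
F6 | step 6 | disulfone cycloadduct of F5 (racemic) | O=S(=O)(c4ccccc4)C1C(S(=O)(=O)c5ccccc5)[C@@]2(C)O[C@]1(CO[Si](C)(C)C(C)(C)C)C3=C2CCC(C)=C3
F7 | step 6 | 1-[(tert-butyldimethylsilyloxy)methyl]-4,7-dimethyl-1,4,5,6-tetrahydro-1,4-epoxynaphthalene (racemic) | C1=C[C@@]2(C)O[C@]1(CO[Si](C)(C)C(C)(C)C)C3=C2CCC(C)=C3
F8 | step 6 | (4,7-dimethyl-1,4,5,6-tetrahydro-1,4-epoxynaphthalen-1-yl)methanol (racemic) | C1=C[C@@]2(C)O[C@]1(CO)C3=C2CCC(C)=C3
F9 | step 6 | dimethylsilyl ether of F8 (not isolated) | C1=C[C@@]2(C)O[C@]1(CO[SiH](C)C)C3=C2CCC(C)=C3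
F10 | step 6 | exo-fused 2,2-dimethyl-1,2-oxasilolane from F9 (not isolated) | C[Si]4(C)[C@H]1C[C@@]2(C)O[C@]1(CO4)C3=C2CCC(C)=C3
F11 | step 6 | exo-1-(hydroxymethyl)-4,7-dimethyl-1,2,3,4,5,6-hexahydro-1,4-epoxynaphthalen-2-ol (racemic) | O[C@H]1C[C@@]2(C)O[C@]1(CO)C3=C2CCC(C)=C3
F12 | step 6 | bis(triethylsilyl) ether of F11 | CC[Si](CC)(CC)O[C@H]1C[C@@]2(C)O[C@]1(CO[Si](CC)(CC)CC)C3=C2CCC(C)=C3
F13 | step 6 | exo-2-(triethylsilyloxy)-4,7-dimethyl-1,2,3,4,5,6-hexahydro-1,4-epoxynaphthalene-1-carbaldehyde | CC[Si](CC)(CC)O[C@H]1C[C@@]2(C)O[C@]1(C=O)C3=C2CCC(C)=C3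
F14 | step 6 | triethylsilyl ether of 13 | CC[Si](CC)(CC)O[C@H]1C[C@@]2(C)O[C@]1(C#C)C3=C2CCC(C)=C3
F0 | step 10 | none | none
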